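The cyclohexa-2,5-dienone ring (C1 carbonyl, C2 allyl, C3 H, quaternary C4, C5 OMe, C6 H) is built last from an open chain. It is read as the methanol adduct of an alkynone (C5≡C6–C1=O) condensed through C2 with an aldehyde carbon C3. One methoxide-catalysed operation on an acyclic keto ynal installs the C5 methoxy group, equilibrates the E/Z enol ethers and closes C2=C3 by aldol condensation. It exploits quaternary C4, which leaves the aldehyde and the γ-position without acidic hydrogen, so only C2 can enolise. C4 and the side-chain stereocentre are set beforehand by copper–boron addition, Zweifel coupling, Sharpless epoxidation and invertive epoxide methanolysis.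

Key step: step 11

Remark: C1–C6 are the dienone ring atoms defined above and C8 is the side-chain methine. Commercial (E)-isoeugenol is taken as the pure E isomer. "Aryl" in the names means 3-methoxy-4-(triisopropylsilyloxy)phenyl.

Step 1
Reactants: 1 (E)-isoeugenol
Product: 2 (E)-isoeugenol triisopropylsilyl ether
Conditions: TIPSCl, imidazole, DMF, rt
Reagents that add atoms: triisopropylsilyl chloride, CC(C)[Si](Cl)(C(C)C)C(C)C
Why: Imidazole-promoted silylation of a phenol; the bulky aryl TIPS ether should survive the alkoxide, organolithium and Lewis-acid steps that follow, and no stereocentre is formed.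

Step 2
Reactants: 2 (E)-isoeugenol triisopropylsilyl ether
Product: 3 (R)-2-[1-(aryl)propan-2-yl]-4,4,5,5-tetramethyl-1,3,2-dioxaborolane
Conditions: B2pin2, MeOH (2 equiv), CuCl (5 mol%), chiral imidazolinium salt (NHC precursor, 5 mol%, the enantiomer that gives R), NaOt-Bu (20 mol%), THF, −50 °C
Reagents that add atoms: bis(pinacolato)diboron, CC1(C)OB(OC1(C)C)B1OC(C)(C)C(C)(C)O1
Why: Enantioselective NHC–copper-catalysed protoboration of a β-alkylstyrene: Cu–Bpin adds syn with copper at the benzylic carbon and boron at the methyl-bearing carbon, methanol protonates the C–Cu bond, and the facial control of the chosen catalyst enantiomer sets C8 as R.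

Step 3
Reactants: 4 2-bromoprop-2-en-1-ol
Product: 5 2-bromo-3-(2-methoxypropan-2-yloxy)prop-1-ene (MIP ether)
Conditions: 2-methoxypropene, PPTS (cat.), CH2Cl2, 0 °C
Reagents that add atoms: 2-methoxypropene, COC(C)=C
Why: Acid-catalysed addition of the alcohol to an enol ether gives an achiral mixed acetal that tolerates tert-butyllithium and is removed by mild acid.

Step 4
Reactants: 3 (R)-boronic ester; 5 MIP ether of 2-bromoallyl alcohol
Product: 10 (3R)-4-(aryl)-3-methyl-2-methylidenebutan-1-ol, via alkenyllithium 6 (not isolated), via lithium boronate complex 7 (not isolated), via beta-iodo boronic ester 8 (not isolated), via MIP-protected allylic ether 9 (not isolated)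
Conditions: 5, t-BuLi (2 equiv), Et2O, −78 °C; 3, THF, −78 to 0 °C; I2, THF, −78 °C; NaOMe, MeOH, −78 °C to rt; then PPTS (cat.), MeOH, rt
Reagents that add atoms: none
Why: Zweifel olefination: bromine–lithium exchange, boronate complex formation, iodine-triggered 1,2-migration of the secondary alkyl group with retention at C8 and methoxide-induced anti elimination of boron and iodine join C8 to C4, and mild methanolysis of the acetal frees the allylic alcohol.

Step 5
Reactants: 10 allylic alcohol
Product: 11 {(2S)-2-[(2R)-1-(aryl)propan-2-yl]oxiran-2-yl}methanol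
Conditions: Ti(Oi-Pr)4 (10 mol%), L-(+)-DIPT (12 mol%), TBHP, 4 Å MS, CH2Cl2, −20 °C
Reagents that add atoms: tert-butyl hydroperoxide, CC(C)(C)OO
Why: Sharpless asymmetric epoxidation of a 2-substituted allylic alcohol: the L-(+)-tartrate catalyst delivers oxygen to the face that gives the 2S series of epoxy alcohols, so C4 is set under reagent control that should override the neighbouring C8 centre.

Step 6
Reactants: 11 epoxy alcohol
Product: 12 (2R)-2-[(2R)-1-(aryl)propan-2-yl]oxirane-2-carbaldehyde
Conditions: TEMPO (cat.), PhI(OAc)2, CH2Cl2, rt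
Reagents that add atoms: none
Why: Oxoammonium (TEMPO/BAIB) oxidation of the primary alcohol runs without base, and the aldehyde has no α-hydrogen.

Step 7
Reactants: 12 epoxy aldehyde
Product: 13 (2S)-2-ethynyl-2-[(2R)-1-(aryl)propan-2-yl]oxirane
Conditions: dimethyl (1-diazo-2-oxopropyl)phosphonate, K2CO3, MeOH, 0 °C to rt
Reagents that add atoms: Ohira–Bestmann reagent, COP(=O)(OC)C(=[N+]=[N-])C(C)=O
Why: Ohira–Bestmann (Seyferth–Gilbert) homologation converts the non-enolisable aldehyde into the terminal alkyne without breaking any bond at C4 or C8.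

Step 8
Reactants: 13 alkynyl epoxide
Product: 14 (2R,3R)-2-ethynyl-2-methoxy-4-(aryl)-3-methylbutan-1-ol
Conditions: BF3·OEt2 (5 mol%), MeOH–CH2Cl2, −40 to 0 °C
Reagents that add atoms: methanol, CO
Why: Lewis-acid-catalysed alcoholysis of a 2,2-disubstituted propargylic epoxide is a borderline SN2 opening at the tertiary carbon that best carries positive charge, so methanol enters C4 anti to the departing oxygen (inversion, 2S epoxide to 2R ether) and the epoxide CH2–O becomes the primary alcohol.

Step 9
Reactants: 14 methoxy alkynol; 15 pent-4-enal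
Product: 17 (2R)-2-methoxy-2-[(2R)-1-(aryl)propan-2-yl]non-8-en-3-yne-1,5-diol (both C5 epimers), via dilithio derivative 16 (not isolated)
Conditions: n-BuLi (2.1 equiv), THF, −78 °C; 15; then H2O
Reagents that add atoms: none
Why: Double deprotonation gives the alkoxide acetylide, whose carbon end adds 1,2 to the aldehyde (acetylide addition); the new carbinol centre forms unselectively and is erased in the next step.

Step 10
Reactants: 17 diol
Product: 18 (2R)-2-methoxy-2-[(2R)-1-(aryl)propan-2-yl]-5-oxonon-8-en-3-ynal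
Conditions: Dess–Martin periodinane (2.5 equiv), CH2Cl2, 0 °C to rt
Reagents that add atoms: none
Why: Dess–Martin oxidation turns the primary alcohol into the non-enolisable aldehyde and the propargylic alcohol into the ynone in one neutral operation that leaves C4 and C8 untouched.

Step 11
Reactants: 18 keto ynal
Product: 21 (4S)-2-allyl-4,5-dimethoxy-4-[(2R)-1-(aryl)propan-2-yl]cyclohexa-2,5-dien-1-one, via beta-methoxy enone 19 (not isolated), via aldol adduct 20 (not isolated)
Conditions: NaOMe (0.2 equiv), MeOH, 0 °C to rt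
Reagents that add atoms: methanol, CO
Why: Methoxide adds to the β-carbon C5 of the alkynone (oxa-Michael) to give enone 19 as an E/Z mixture that interconverts by reversible methoxide addition–elimination; the cross-conjugated enolate at C2 of the isomer with C4 cis to C1 then attacks the aldehyde carbon C3, and E1cB loss of water from aldol 20 gives the dienone irreversibly. The closest known reaction types are alkoxide addition to ynones and the intramolecular aldol condensation that ends a Robinson annulation. The six-membered ring closes in the 6-(enolendo)-exo-trig mode by forming C2–C3. No lasting stereocentre is created: C4 and C8 carry no exchangeable hydrogen and no bond to them is broken, and the transient centres at C2 and C3 vanish on dehydration. The step needs methanol addition at C5 only (secured by the ynone polarity), enolisation at C2 only (secured because quaternary C4 leaves no γ-hydrogen and no aldehyde α-hydrogen) and selection of one enol ether geometry (secured by Curtin–Hammett funnelling, since only that isomer can reach the aldehyde).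

Step 12
Reactants: 21 silyl-protected dienone
Product: 22 (4S)-2-allyl-4-[(2R)-1-(4-hydroxy-3-methoxyphenyl)propan-2-yl]-4,5-dimethoxycyclohexa-2,5-dien-1-one (target)
Conditions: TBAF, AcOH, THF, 0 °C
Reagents that add atoms: none
Why: Fluoride cleaves the aryl silyl ether under acetic acid buffering so that no free phenoxide adds to the dienone, nothing else is fluoride-labile, and any phenol already freed by methoxide in step 11 converges on the same product.

Compound list
1 | (E)-isoeugenol | C/C=C/c1ccc(O)c(OC)c1 | starting material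
2 | (E)-isoeugenol triisopropylsilyl ether | C/C=C/c1ccc(O[Si](C(C)C)(C(C)C)C(C)C)c(OC)c1 | intermediate
3 | (R)-2-[1-(aryl)propan-2-yl]-4,4,5,5-tetramethyl-1,3,2-dioxaborolane | CC1(C)OB(OC1(C)C)[C@H](C)Cc2ccc(O[Si](C(C)C)(C(C)C)C(C)C)c(OC)c2 | intermediate
4 | 2-bromoprop-2-en-1-ol | OCC(Br)=C | starting material
5 | 2-bromo-3-(2-methoxypropan-2-yloxy)prop-1-ene | C=C(Br)COC(C)(C)OC | intermediate
6 | [3-(2-methoxypropan-2-yloxy)prop-1-en-2-yl]lithium | [Li]C(=C)COC(C)(C)OC | intermediate
7 | lithium boronate complex of 3 and 6 | [Li+].CC1(C)O[B-](OC1(C)C)(C(=C)COC(C)(C)OC)[C@H](C)Cc2ccc(O[Si](C(C)C)(C(C)C)C(C)C)c(OC)c2 | intermediate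
8 | β-iodo tertiary boronic ester (C4 undefined, C8 R) | CC1(C)OB(OC1(C)C)C(CI)(COC(C)(C)OC)[C@H](C)Cc2ccc(O[Si](C(C)C)(C(C)C)C(C)C)c(OC)c2 | intermediate
9 | MIP ether of allylic alcohol 10 | C=C(COC(C)(C)OC)[C@H](C)Cc1ccc(O[Si](C(C)C)(C(C)C)C(C)C)c(OC)c1 | intermediate
10 | (3R)-4-(aryl)-3-methyl-2-methylidenebutan-1-ol | C=C(CO)[C@H](C)Cc1ccc(O[Si](C(C)C)(C(C)C)C(C)C)c(OC)c1 | intermediate
11 | {(2S)-2-[(2R)-1-(aryl)propan-2-yl]oxiran-2-yl}methanol | C1O[C@@]1([C@H](C)Cc2ccc(O[Si](C(C)C)(C(C)C)C(C)C)c(OC)c2)CO | intermediate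
12 | (2R)-2-[(2R)-1-(aryl)propan-2-yl]oxirane-2-carbaldehyde | C1O[C@@]1([C@H](C)Cc2ccc(O[Si](C(C)C)(C(C)C)C(C)C)c(OC)c2)C=O | intermediate
13 | (2S)-2-ethynyl-2-[(2R)-1-(aryl)propan-2-yl]oxirane | C1O[C@@]1([C@H](C)Cc2ccc(O[Si](C(C)C)(C(C)C)C(C)C)c(OC)c2)C#C | intermediate
14 | (2R,3R)-2-ethynyl-2-methoxy-4-(aryl)-3-methylbutan-1-ol | OC[C@@](OC)([C@H](C)Cc1ccc(O[Si](C(C)C)(C(C)C)C(C)C)c(OC)c1)C#C | intermediate
15 | pent-4-enal | C=CCCC=O | starting material
16 | O,C-dilithio derivative of 14 | [Li]OC[C@@](OC)([C@H](C)Cc1ccc(O[Si](C(C)C)(C(C)C)C(C)C)c(OC)c1)C#C[Li] | intermediate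
17 | (2R)-2-methoxy-2-[(2R)-1-(aryl)propan-2-yl]non-8-en-3-yne-1,5-diol (C5 epimers) | OC[C@@](OC)([C@H](C)Cc1ccc(O[Si](C(C)C)(C(C)C)C(C)C)c(OC)c1)C#CC(O)CCC=C | intermediate
18 | (2R)-2-methoxy-2-[(2R)-1-(aryl)propan-2-yl]-5-oxonon-8-en-3-ynal | O=C[C@@](OC)([C@H](C)Cc1ccc(O[Si](C(C)C)(C(C)C)C(C)C)c(OC)c1)C#CC(=O)CCC=C | intermediate
19 | (2R)-2,3-dimethoxy-2-[(2R)-1-(aryl)propan-2-yl]-5-oxonona-3,8-dienal (E/Z mixture) | O=C[C@@](OC)([C@H](C)Cc1ccc(O[Si](C(C)C)(C(C)C)C(C)C)c(OC)c1)C(OC)=CC(=O)CCC=C | intermediate
20 | (4S)-6-allyl-5-hydroxy-3,4-dimethoxy-4-[(2R)-1-(aryl)propan-2-yl]cyclohex-2-en-1-one (C5, C6 undefined) | C=CCC1C(O)[C@@](OC)([C@H](C)Cc2ccc(O[Si](C(C)C)(C(C)C)C(C)C)c(OC)c2)C(OC)=CC1=O | intermediate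
21 | (4S)-2-allyl-4,5-dimethoxy-4-[(2R)-1-(aryl)propan-2-yl]cyclohexa-2,5-dien-1-one | C=CCC1=C[C@@](OC)([C@H](C)Cc2ccc(O[Si](C(C)C)(C(C)C)C(C)C)c(OC)c2)C(OC)=CC1=O | intermediate
22 | (4S)-2-allyl-4-[(2R)-1-(4-hydroxy-3-methoxyphenyl)propan-2-yl]-4,5-dimethoxycyclohexa-2,5-dien-1-one | C=CCC1=C[C@@](OC)([C@H](C)Cc2ccc(O)c(OC)c2)C(OC)=CC1=O | target

Total step count: 12. Longest linear sequence: 11 steps (1, 2, 4–12).

Steps most likely to fail

Step 11. Methoxide may attack the aldehyde and expel the C4 carbanion with loss of methyl formate (deformylation) before the ring closes. The enol ether isomers may also interconvert too slowly to feed the cyclisation. The fallback separates the events and never exposes the aldehyde to a nucleophilic base. It sets out from diol 17. MnO2 oxidises only the propargylic alcohol to the hydroxy ynone F1. NaOMe in MeOH adds methanol and equilibrates the geometry at the stage of the hydroxy β-methoxy enone F2. Dess–Martin oxidation then gives 19, whose kinetic lithium enolate (LiHMDS, THF, −78 °C) closes to aldol 20. DBU in warm toluene removes water, and the route is rejoined at 21.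

Step 8. Methanol may open the epoxide at the CH2 terminus. Partial ionisation may erode the configuration at C4, or the electron-rich arene may capture the activated epoxide in a Friedel–Crafts sense. The fallback never breaks the C4–O bond. It sets out from allylic alcohol 10. Sharpless epoxidation with D-(−)-DIPT gives the C4-epimeric epoxy alcohol F3. TEMPO/PhI(OAc)2 gives the epoxy aldehyde F4, and Ohira–Bestmann homologation gives the alkynyl epoxide F5. Sodium 4-methoxybenzyl oxide in DMF opens the epoxide at CH2 by SN2, and the tertiary alkoxide is trapped in the same flask with MeI to give the PMB-protected methyl ether F6. DDQ then removes the PMB group, and the route is rejoined at 14.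

Step 4. Complexation of the hindered secondary boronic ester with the α-branched alkenyllithium may be incomplete or reversible, and the migration may then compete with decomposition of the organolithium. The fallback builds the 1,1-disubstituted alkene from an alkyne instead. It sets out from boronic ester 3. α-Lithiated vinyl N,N-diisopropylcarbamate (LDA), then iodine and methoxide, give the vinyl carbamate F7 with retention at C8. Excess LDA eliminates the carbamate to give the terminal alkyne F8. Nickel-catalysed α-selective hydroalumination (Ni(dppp)Cl2, DIBAL-H) followed by paraformaldehyde places the CH2OH group on the internal carbon, and the route is rejoined at 10.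

Further compounds
F1 | step 11 | (2R)-1-hydroxy-2-methoxy-2-[(2R)-1-(aryl)propan-2-yl]non-8-en-3-yn-5-one | OC[C@@](OC)([C@H](C)Cc1ccc(O[Si](C(C)C)(C(C)C)C(C)C)c(OC)c1)C#CC(=O)CCC=C
F2 | step 11 | (2S)-1-hydroxy-2,3-dimethoxy-2-[(2R)-1-(aryl)propan-2-yl]nona-3,8-dien-5-one (E/Z mixture) | OC[C@@](OC)([C@H](C)Cc1ccc(O[Si](C(C)C)(C(C)C)C(C)C)c(OC)c1)C(OC)=CC(=O)CCC=C
F3 | step 8 | {(2R)-2-[(2R)-1-(aryl)propan-2-yl]oxiran-2-yl}methanol | C1O[C@]1([C@H](C)Cc2ccc(O[Si](C(C)C)(C(C)C)C(C)C)c(OC)c2)CO
F4 | step 8 | (2S)-2-[(2R)-1-(aryl)propan-2-yl]oxirane-2-carbaldehyde | C1O[C@]1([C@H](C)Cc2ccc(O[Si](C(C)C)(C(C)C)C(C)C)c(OC)c2)C=O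
F5 | step 8 | (2R)-2-ethynyl-2-[(2R)-1-(aryl)propan-2-yl]oxirane | C1O[C@]1([C@H](C)Cc2ccc(O[Si](C(C)C)(C(C)C)C(C)C)c(OC)c2)C#C
F6 | step 8 | 4-methoxybenzyl ether of 14 | COc1ccc(COC[C@@](OC)([C@H](C)Cc2ccc(O[Si](C(C)C)(C(C)C)C(C)C)c(OC)c2)C#C)cc1
F7 | step 4 | (3R)-4-(aryl)-3-methylbut-1-en-2-yl N,N-diisopropylcarbamate | C=C(OC(=O)N(C(C)C)C(C)C)[C@H](C)Cc1ccc(O[Si](C(C)C)(C(C)C)C(C)C)c(OC)c1
F8 | step 4 | (3R)-4-(aryl)-3-methylbut-1-yne | C#C[C@H](C)Cc1ccc(O[Si](C(C)C)(C(C)C)C(C)C)c(OC)c1
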